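**Retrosynthetic overview**
- The target is a (2S)-5,7-dihydroxyflavanone whose C2 aryl group is ring A of a trans-(2R,3S)-2-aryl-3-(hydroxymethyl)-2,3-dihydrobenzofuran. The last C–C disconnection is the flavanone C2–aryl bond: asymmetric 1,4-addition of an arylboronic acid to 5,7-bis(benzyloxy)chromone, followed by hydrogenolysis of all benzyl ethers.
- The strategy rests on one feature: C2 of the dihydrobenzofuran is benzylic to a 4-hydroxy-3-methoxyphenyl ring. Its para OH can expel a benzylic leaving group, so the O1–C2 bond is cut back to a para-quinone methide held next to the C7a phenol oxygen of ring A. The precursor is a 2-(2-hydroxyaryl)-1-aryl-propane-1,3-diol in which only the future C3 has to be defined.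
- That diol comes from an Evans syn-aldol of an (R)-4-benzyloxazolidinone arylacetyl imide with O-allylvanillin, LiBH4 cleavage and non-acidic removal of both allyl ethers. The arylacetic acid comes from 2,3-dihydroxybenzaldehyde by 3-O-benzylation, bromination, allylation and one-carbon homologation.
- Ring order: dihydrofuran ring (step 11), then the pyranone ring of the chromone built separately (step 15) and turned into the flavanone ring at the coupling (step 16).

Key step: step 11

Remark on the chemistry: the sense of induction of the t-BuPyOX ligand on the chromone is taken from its enone-face model. The (S) ligand gives (R)-3-aryl-3-methylcyclohexanones, which maps onto 2R flavanones, so the (R) ligand is specified for the 2S centre.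

**Route**

Step 1
Reactants: 1 2,3-dihydroxybenzaldehyde
Product: 2 3-(benzyloxy)-2-hydroxybenzaldehyde
Conditions: NaH (2.2 equiv), DMSO, rt; BnBr (1.0 equiv), rt; aqueous acid work-up
Reagents that add atoms: benzyl bromide, BrCc1ccccc1
Why: In the dianion the 2-phenoxide is conjugated with and chelated to the ortho formyl group and is the weaker nucleophile, so one equivalent of benzyl bromide should alkylate O3 selectively (Williamson ether synthesis).

Step 2
Reactants: 2 3-(benzyloxy)-2-hydroxybenzaldehyde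
Product: 3 3-(benzyloxy)-5-bromo-2-hydroxybenzaldehyde
Conditions: Br2 (1.05 equiv), NaOAc, AcOH, rt
Reagents that add atoms: bromine, BrBr
Why: Electrophilic aromatic bromination should go to C5, para to the free phenol and meta to the formyl group, as in the bromination of ortho-vanillin, while the unactivated benzyl ring is left alone.

Step 3
Reactants: 3 3-(benzyloxy)-5-bromo-2-hydroxybenzaldehyde
Product: 4 2-(allyloxy)-3-(benzyloxy)-5-bromobenzaldehyde
Conditions: allyl bromide, K2CO3, DMF, 50 °C
Reagents that add atoms: allyl bromide, C=CCBr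
Why: Williamson allylation caps the ring A phenol with a group that tolerates base, hydride, boron Lewis acid and aqueous acid and that can later be removed without acid.

Step 4
Reactants: 4 2-(allyloxy)-3-(benzyloxy)-5-bromobenzaldehyde
Product: 5 2-(allyloxy)-1-(benzyloxy)-5-bromo-3-(2-methoxyethenyl)benzene (E/Z mixture)
Conditions: MeOCH2PPh3Cl, KOtBu, THF, 0 °C to rt
Reagents that add atoms: (methoxymethyl)triphenylphosphonium chloride, COC[P+](c1ccccc1)(c1ccccc1)c1ccccc1.[Cl-]
Why: Wittig methoxymethylenation of the aryl aldehyde adds the one carbon that is needed, and the alkene geometry is irrelevant because both isomers hydrolyse to the same aldehyde.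

Step 5
Reactants: 5 2-(allyloxy)-1-(benzyloxy)-5-bromo-3-(2-methoxyethenyl)benzene
Product: 7 2-[2-(allyloxy)-3-(benzyloxy)-5-bromophenyl]acetic acid, via arylacetaldehyde 6 (not isolated)
Conditions: 2 M aq. HCl, THF, 45 °C; extractive work-up, crude aldehyde taken on at once: NaClO2, NaH2PO4, 2-methyl-2-butene, t-BuOH/THF/H2O, 0 °C to rt
Reagents that add atoms: water, O; sodium chlorite, [Na+].[O-]Cl=O
Why: Acid hydrolysis of the enol ether gives the air-sensitive arylacetaldehyde, which is oxidised immediately by the Pinnick oxidation, with excess 2-methyl-2-butene taking up hypochlorous acid so that the allyl ether and the electron-rich ring are spared.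

Step 6
Reactants: 7 2-[2-(allyloxy)-3-(benzyloxy)-5-bromophenyl]acetic acid
Product: 9 (4R)-3-{2-[2-(allyloxy)-3-(benzyloxy)-5-bromophenyl]acetyl}-4-benzyl-1,3-oxazolidin-2-one, via mixed pivalic anhydride 8 (not isolated)
Conditions: PivCl, Et3N, THF, −20 °C; then LiCl, (R)-4-benzyl-1,3-oxazolidin-2-one, −20 °C to rt
Reagents that add atoms: (R)-4-benzyl-1,3-oxazolidin-2-one, O=C1N[C@H](Cc2ccccc2)CO1
Why: N-Acylation of the oxazolidinone through the mixed anhydride (LiCl-assisted acyl transfer) should occur at the less hindered arylacetyl carbonyl and not at the pivaloyl carbonyl.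

Step 7
Reactants: 10 vanillin
Product: 11 4-(allyloxy)-3-methoxybenzaldehyde
Conditions: allyl bromide, K2CO3, DMF, rt
Reagents that add atoms: allyl bromide, C=CCBr
Why: Williamson allylation masks the phenol with the same group as on ring A, so that one operation later frees both.

Step 8
Reactants: 9 (4R)-3-{2-[2-(allyloxy)-3-(benzyloxy)-5-bromophenyl]acetyl}-4-benzyl-1,3-oxazolidin-2-one; 11 4-(allyloxy)-3-methoxybenzaldehyde
Product: 13 (4R)-3-[(2R,3R)-2-[2-(allyloxy)-3-(benzyloxy)-5-bromophenyl]-3-[4-(allyloxy)-3-methoxyphenyl]-3-hydroxypropanoyl]-4-benzyl-1,3-oxazolidin-2-one, via Z boron enolate 12 (not isolated)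
Conditions: Bu2BOTf, iPr2NEt, CH2Cl2, −78 to 0 °C; 11, −78 to 0 °C; pH 7 phosphate buffer, MeOH, 30% H2O2, 0 °C
Reagents that add atoms: none
Why: Evans syn-aldol: soft enolisation gives the Z boron enolate, which should react through a Zimmerman–Traxler chair on the face opposite the benzyl group of the (R) auxiliary, setting the α-carbon (the later C3 of the dihydrobenzofuran) as 2R and the carbinol as 3R, the latter being of no consequence later.

Step 9
Reactants: 13 (4R)-3-[(2R,3R)-2-[2-(allyloxy)-3-(benzyloxy)-5-bromophenyl]-3-[4-(allyloxy)-3-methoxyphenyl]-3-hydroxypropanoyl]-4-benzyl-1,3-oxazolidin-2-one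
Product: 14 (1R,2S)-2-[2-(allyloxy)-3-(benzyloxy)-5-bromophenyl]-1-[4-(allyloxy)-3-methoxyphenyl]propane-1,3-diol
Conditions: LiBH4 (2 equiv), MeOH (2 equiv), THF, 0 °C
Reagents that add atoms: none
Why: Reductive removal of the auxiliary: LiBH4 should reduce the exocyclic imide carbonyl to the primary alcohol and leave the aryl bromide and the allyl and benzyl ethers alone, and the stereocentre keeps its geometry (its descriptor changes to 2S only through the priority change from C=O to CH2OH).

Step 10
Reactants: 14 (1R,2S)-2-[2-(allyloxy)-3-(benzyloxy)-5-bromophenyl]-1-[4-(allyloxy)-3-methoxyphenyl]propane-1,3-diol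
Product: 15 (1R,2S)-2-[3-(benzyloxy)-5-bromo-2-hydroxyphenyl]-1-(4-hydroxy-3-methoxyphenyl)propane-1,3-diol
Conditions: Pd(PPh3)4 (5 mol %), morpholine (10 equiv), THF, rt
Reagents that add atoms: none
Why: Tsuji–Trost deallylation: zerovalent palladium ionises both aryl allyl ethers to π-allyl complexes that morpholine intercepts, oxidative addition into the electron-rich aryl bromide should not compete at room temperature, and the absence of acid keeps the benzylic alcohol intact.

Step 11
Reactants: 15 (1R,2S)-2-[3-(benzyloxy)-5-bromo-2-hydroxyphenyl]-1-(4-hydroxy-3-methoxyphenyl)propane-1,3-diol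
Product: 17 [(2R,3S)-7-(benzyloxy)-5-bromo-2-(4-hydroxy-3-methoxyphenyl)-2,3-dihydro-1-benzofuran-3-yl]methanol, via para-quinone methide 16 (not isolated)
Conditions: HCl (1.25 M in MeOH, 2 equiv), MeOH (0.02 M), 0 °C to rt; NaHCO3 quench
Reagents that add atoms: none
Why: Protonation and loss of water from the benzylic carbinol, pushed by the para hydroxyl of the guaiacyl ring, gives the O-protonated para-quinone methide 16; methanol may add reversibly, but the benzylic methyl ether re-ionises under the same conditions. The closest known reaction type is the acid-promoted cyclisation of 2-(2-hydroxyaryl)-1-aryl-1,3-propanediols to trans-2-aryl-3-(hydroxymethyl)-2,3-dihydrobenzofurans (phenylcoumaran formation from quinone methides). The ring A phenol oxygen adds to the methide carbon in a 5-exo-trig closure that forms O1–C2 and the dihydrofuran ring. C2 is the only new stereocentre and is controlled by the existing C3: closure is reversible through the quinone methide, so the product should settle as the trans isomer (2R from 3S) with the aryl and CH2OH groups on opposite faces, and either carbinol epimer of 15 would converge on it. The step needs ionisation of the secondary and not the primary alcohol, and capture by the phenol and not by CH2OH; the first is secured because only C1 is benzylic to a para-hydroxyaryl ring, the second because the phenol closes a five-membered ring whereas CH2OH could only close an oxetane. Loss of formaldehyde to a stilbene is held back by low temperature, dilution and quenching as soon as 15 and its methyl ether are consumed.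

Step 12
Reactants: 17 [(2R,3S)-7-(benzyloxy)-5-bromo-2-(4-hydroxy-3-methoxyphenyl)-2,3-dihydro-1-benzofuran-3-yl]methanol
Product: 18 [(2R,3S)-7-(benzyloxy)-2-[4-(benzyloxy)-3-methoxyphenyl]-5-bromo-2,3-dihydro-1-benzofuran-3-yl]methanol
Conditions: BnBr (1.1 equiv), K2CO3, acetone, rt to 40 °C
Reagents that add atoms: benzyl bromide, BrCc1ccccc1
Why: Chemoselective Williamson etherification: K2CO3 deprotonates the phenol but not the primary alcohol, and capping the phenol removes the quinone-methide-forming group before the metal-catalysed steps.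

Step 13
Reactants: 18 [(2R,3S)-7-(benzyloxy)-2-[4-(benzyloxy)-3-methoxyphenyl]-5-bromo-2,3-dihydro-1-benzofuran-3-yl]methanol
Product: 19 [(2R,3S)-7-(benzyloxy)-2-[4-(benzyloxy)-3-methoxyphenyl]-3-(hydroxymethyl)-2,3-dihydro-1-benzofuran-5-yl]boronic acid
Conditions: B2(OH)4 (3 equiv), chloro(2-dicyclohexylphosphino-2',4',6'-triisopropyl-1,1'-biphenyl)[2-(2'-amino-1,1'-biphenyl)]palladium (second-generation XPhos precatalyst, 2 mol %), XPhos (4 mol %), KOAc (3 equiv), EtOH, 80 °C
Reagents that add atoms: tetrahydroxydiboron, OB(O)B(O)O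
Why: Miyaura-type palladium-catalysed borylation with tetrahydroxydiboron should give the free boronic acid directly from the unhindered aryl bromide, and the mild acetate base tolerates the primary alcohol and the benzyl ethers.

Step 14
Reactants: 20 2',4',6'-trihydroxyacetophenone
Product: 21 1-[2,4-bis(benzyloxy)-6-hydroxyphenyl]ethan-1-one
Conditions: BnBr (2.05 equiv), K2CO3, DMF, rt
Reagents that add atoms: benzyl bromide, BrCc1ccccc1
Why: Williamson benzylation should stop at the bis-ether because the last hydroxyl is held in a hydrogen bond to the ketone and is much less nucleophilic.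

Step 15
Reactants: 21 1-[2,4-bis(benzyloxy)-6-hydroxyphenyl]ethan-1-one
Product: 23 5,7-bis(benzyloxy)-4H-chromen-4-one, via enaminone 22 (not isolated)
Conditions: Me2NCH(OMe)2, toluene, 100 °C; evaporate; conc. aq. HCl, CH2Cl2, 40 °C
Reagents that add atoms: N,N-dimethylformamide dimethyl acetal, COC(OC)N(C)C
Why: Condensation of the methyl ketone with the amide acetal gives the enaminone, and acid then induces intramolecular oxa-Michael addition of the phenol and loss of dimethylamine to close the pyranone ring (enaminone route to chromones).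

Step 16
Reactants: 19 [(2R,3S)-7-(benzyloxy)-2-[4-(benzyloxy)-3-methoxyphenyl]-3-(hydroxymethyl)-2,3-dihydro-1-benzofuran-5-yl]boronic acid; 23 5,7-bis(benzyloxy)-4H-chromen-4-one
Product: 24 (2S)-5,7-bis(benzyloxy)-2-[(2R,3S)-7-(benzyloxy)-2-[4-(benzyloxy)-3-methoxyphenyl]-3-(hydroxymethyl)-2,3-dihydro-1-benzofuran-5-yl]-2,3-dihydro-4H-chromen-4-one
Conditions: 23 (1.5 equiv), Pd(OCOCF3)2 (10 mol %), (R)-4-tert-butyl-2-(pyridin-2-yl)-4,5-dihydro-1,3-oxazole [(R)-t-BuPyOX, 12 mol %], NH4PF6 (30 mol %), H2O (5 equiv), ClCH2CH2Cl, 60 °C, argon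
Reagents that add atoms: none
Why: Hayashi–Miyaura-type asymmetric conjugate addition under cationic divalent palladium: transmetalation of the boronic acid, enantio-determining insertion of the chromone C2=C3 bond into the aryl–palladium bond and protonolysis of the palladium enolate by water, with the face of the chromone chosen by the pyridine-oxazoline ligand (catalyst control, the existing stereocentres being remote) so that the (R) ligand should give the 2S flavanone.

Step 17
Reactants: 24 (2S)-5,7-bis(benzyloxy)-2-[(2R,3S)-7-(benzyloxy)-2-[4-(benzyloxy)-3-methoxyphenyl]-3-(hydroxymethyl)-2,3-dihydro-1-benzofuran-5-yl]-2,3-dihydro-4H-chromen-4-one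
Product: 25 Silyhermin B, (2S)-5,7-dihydroxy-2-[(2R,3S)-7-hydroxy-2-(4-hydroxy-3-methoxyphenyl)-3-(hydroxymethyl)-2,3-dihydro-1-benzofuran-5-yl]-2,3-dihydro-4H-chromen-4-one
Conditions: H2 (1 atm), 10% Pd on carbon, EtOAc/MeOH, rt, stopped at the calculated hydrogen uptake
Reagents that add atoms: none
Why: Catalytic hydrogenolysis should cleave the four aryl benzyl ethers under neutral conditions, which avoids the base-induced ring opening that would racemise the flavanone C2, and aryl benzyl ethers are cleaved faster than the two cyclic benzylic C–O bonds.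

**Compound list**

1 | 2,3-dihydroxybenzaldehyde | O=Cc1cccc(O)c1O | starting material
2 | 3-(benzyloxy)-2-hydroxybenzaldehyde | O=Cc1cccc(OCc2ccccc2)c1O | intermediate
3 | 3-(benzyloxy)-5-bromo-2-hydroxybenzaldehyde | O=Cc1cc(Br)cc(OCc2ccccc2)c1O | intermediate
4 | 2-(allyloxy)-3-(benzyloxy)-5-bromobenzaldehyde | C=CCOc1c(C=O)cc(Br)cc1OCc1ccccc1 | intermediate
5 | 2-(allyloxy)-1-(benzyloxy)-5-bromo-3-(2-methoxyethenyl)benzene (E/Z mixture) | COC=Cc1cc(Br)cc(OCc2ccccc2)c1OCC=C | intermediate
6 | 2-[2-(allyloxy)-3-(benzyloxy)-5-bromophenyl]acetaldehyde | O=CCc1cc(Br)cc(OCc2ccccc2)c1OCC=C | intermediate (not isolated)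
7 | 2-[2-(allyloxy)-3-(benzyloxy)-5-bromophenyl]acetic acid | OC(=O)Cc1cc(Br)cc(OCc2ccccc2)c1OCC=C | intermediate
8 | 2-[2-(allyloxy)-3-(benzyloxy)-5-bromophenyl]acetic pivalic anhydride | CC(C)(C)C(=O)OC(=O)Cc1cc(Br)cc(OCc2ccccc2)c1OCC=C | intermediate (not isolated)
9 | (4R)-3-{2-[2-(allyloxy)-3-(benzyloxy)-5-bromophenyl]acetyl}-4-benzyl-1,3-oxazolidin-2-one | O=C(Cc1cc(Br)cc(OCc2ccccc2)c1OCC=C)N1C(=O)OC[C@H]1Cc1ccccc1 | intermediate
10 | vanillin (4-hydroxy-3-methoxybenzaldehyde) | COc1cc(C=O)ccc1O | starting material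
11 | 4-(allyloxy)-3-methoxybenzaldehyde | COc1cc(C=O)ccc1OCC=C | intermediate
12 | Z dibutylboron enolate of 9 | CCCCB(CCCC)O/C(N1C(=O)OC[C@H]1Cc1ccccc1)=C\c1cc(Br)cc(OCc2ccccc2)c1OCC=C | intermediate (not isolated)
13 | (4R)-3-[(2R,3R)-2-[2-(allyloxy)-3-(benzyloxy)-5-bromophenyl]-3-[4-(allyloxy)-3-methoxyphenyl]-3-hydroxypropanoyl]-4-benzyl-1,3-oxazolidin-2-one | COc1cc([C@H](O)[C@H](C(=O)N2C(=O)OC[C@H]2Cc2ccccc2)c2cc(Br)cc(OCc3ccccc3)c2OCC=C)ccc1OCC=C | intermediate
14 | (1R,2S)-2-[2-(allyloxy)-3-(benzyloxy)-5-bromophenyl]-1-[4-(allyloxy)-3-methoxyphenyl]propane-1,3-diol | COc1cc([C@H](O)[C@H](CO)c2cc(Br)cc(OCc3ccccc3)c2OCC=C)ccc1OCC=C | intermediate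
15 | (1R,2S)-2-[3-(benzyloxy)-5-bromo-2-hydroxyphenyl]-1-(4-hydroxy-3-methoxyphenyl)propane-1,3-diol | COc1cc([C@H](O)[C@H](CO)c2cc(Br)cc(OCc3ccccc3)c2O)ccc1O | intermediate
16 | 4-{(2S)-2-[3-(benzyloxy)-5-bromo-2-hydroxyphenyl]-3-hydroxypropylidene}-2-methoxycyclohexa-2,5-dien-1-one (para-quinone methide, O-protonated under the conditions) | COC1=CC(=C[C@H](CO)c2cc(Br)cc(OCc3ccccc3)c2O)C=CC1=O | intermediate (not isolated)
17 | [(2R,3S)-7-(benzyloxy)-5-bromo-2-(4-hydroxy-3-methoxyphenyl)-2,3-dihydro-1-benzofuran-3-yl]methanol | COc1cc([C@@H]2Oc3c(OCc4ccccc4)cc(Br)cc3[C@H]2CO)ccc1O | intermediate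
18 | [(2R,3S)-7-(benzyloxy)-2-[4-(benzyloxy)-3-methoxyphenyl]-5-bromo-2,3-dihydro-1-benzofuran-3-yl]methanol | COc1cc([C@@H]2Oc3c(OCc4ccccc4)cc(Br)cc3[C@H]2CO)ccc1OCc1ccccc1 | intermediate
19 | [(2R,3S)-7-(benzyloxy)-2-[4-(benzyloxy)-3-methoxyphenyl]-3-(hydroxymethyl)-2,3-dihydro-1-benzofuran-5-yl]boronic acid | COc1cc([C@@H]2Oc3c(OCc4ccccc4)cc(B(O)O)cc3[C@H]2CO)ccc1OCc1ccccc1 | intermediate
20 | 2',4',6'-trihydroxyacetophenone | CC(=O)c1c(O)cc(O)cc1O | starting material
21 | 1-[2,4-bis(benzyloxy)-6-hydroxyphenyl]ethan-1-one | CC(=O)c1c(O)cc(OCc2ccccc2)cc1OCc1ccccc1 | intermediate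
22 | (E)-1-[2,4-bis(benzyloxy)-6-hydroxyphenyl]-3-(dimethylamino)prop-2-en-1-one | CN(C)/C=C/C(=O)c1c(O)cc(OCc2ccccc2)cc1OCc1ccccc1 | intermediate (not isolated)
23 | 5,7-bis(benzyloxy)-4H-chromen-4-one | O=c1ccoc2cc(OCc3ccccc3)cc(OCc3ccccc3)c12 | intermediate
24 | (2S)-5,7-bis(benzyloxy)-2-[(2R,3S)-7-(benzyloxy)-2-[4-(benzyloxy)-3-methoxyphenyl]-3-(hydroxymethyl)-2,3-dihydro-1-benzofuran-5-yl]-2,3-dihydro-4H-chromen-4-one | COc1cc([C@@H]2Oc3c(OCc4ccccc4)cc([C@@H]4CC(=O)c5c(OCc6ccccc6)cc(OCc6ccccc6)cc5O4)cc3[C@H]2CO)ccc1OCc1ccccc1 | intermediate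
25 | Silyhermin B | COc1cc([C@@H]2Oc3c(O)cc([C@@H]4CC(=O)c5c(O)cc(O)cc5O4)cc3[C@H]2CO)ccc1O | target

**Step count and risks**

Total step count: 17. Longest linear sequence: 14 steps (steps 1–6, 8–13, 16 and 17).

The three steps most likely to fail:

1. Step 16. The doubly oxygenated chromone is a poor acceptor, so insertion may be slow, protodeboronation of the boronic acid may outrun it, and facial discrimination may be incomplete. The fallback builds the flavanone by the chalcone route, setting out from 18 and 21.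
   - Bromide 18 would be converted with n-BuLi (2.2 equiv, THF, −78 °C) and DMF into (2R,3S)-7-(benzyloxy)-2-[4-(benzyloxy)-3-methoxyphenyl]-3-(hydroxymethyl)-2,3-dihydro-1-benzofuran-5-carbaldehyde F1.
   - Claisen–Schmidt condensation of F1 with acetophenone 21 (KOH, EtOH, rt) would give (E)-1-[2,4-bis(benzyloxy)-6-hydroxyphenyl]-3-[(2R,3S)-7-(benzyloxy)-2-[4-(benzyloxy)-3-methoxyphenyl]-3-(hydroxymethyl)-2,3-dihydro-1-benzofuran-5-yl]prop-2-en-1-one F2.
   - Oxa-Michael ring closure (NaOAc, EtOH, reflux) would give 24 together with its flavanone C2 epimer, the (2R)-diastereomer of 24 F3. The two are diastereomers and would be separated by preparative HPLC, and F3 can be reopened to F2 with base and recycled.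
   - The route is rejoined at 24.

2. Step 11. The benzylic cation may fragment with loss of formaldehyde to a stilbene, the quinone methide may be captured intermolecularly, or prolonged acid may be needed for full trans equilibration. The fallback generates the neutral quinone methide in two stages without standing acid, setting out from 15.
   - Me3SiBr (CH2Cl2, −20 °C) would convert the benzylic alcohol into 4-{(2S)-2-[3-(benzyloxy)-5-bromo-2-hydroxyphenyl]-1-bromo-3-hydroxypropyl}-2-methoxyphenol F4 (either C1 epimer).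
   - Shaking with aqueous NaHCO3 at 0 °C would eliminate HBr to the quinone methide 16, which closes to 17.
   - The route is rejoined at 17.

3. Step 9. The lithium aldolate of an electron-rich benzylic carbinol may undergo retro-aldol cleavage, and the doubly activated α-carbon may epimerise before the imide is reduced. The fallback masks the alkoxide first, setting out from 13.
   - Silylation (Et3SiOTf, 2,6-lutidine, CH2Cl2, −78 °C) would give the triethylsilyl ether of 13, F5.
   - Reduction (LiBH4, THF, 0 °C) would give (2S,3R)-2-[2-(allyloxy)-3-(benzyloxy)-5-bromophenyl]-3-[4-(allyloxy)-3-methoxyphenyl]-3-(triethylsilyloxy)propan-1-ol F6.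
   - Desilylation (Bu4NF, AcOH, THF, 0 °C) rejoins the route at 14.

Further compounds
F1 | step 16 | (2R,3S)-7-(benzyloxy)-2-[4-(benzyloxy)-3-methoxyphenyl]-3-(hydroxymethyl)-2,3-dihydro-1-benzofuran-5-carbaldehyde | COc1cc([C@@H]2Oc3c(OCc4ccccc4)cc(C=O)cc3[C@H]2CO)ccc1OCc1ccccc1
F2 | step 16 | (E)-1-[2,4-bis(benzyloxy)-6-hydroxyphenyl]-3-[(2R,3S)-7-(benzyloxy)-2-[4-(benzyloxy)-3-methoxyphenyl]-3-(hydroxymethyl)-2,3-dihydro-1-benzofuran-5-yl]prop-2-en-1-one | COc1cc([C@@H]2Oc3c(OCc4ccccc4)cc(/C=C/C(=O)c4c(O)cc(OCc5ccccc5)cc4OCc4ccccc4)cc3[C@H]2CO)ccc1OCc1ccccc1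
F3 | step 16 | (2R)-5,7-bis(benzyloxy)-2-[(2R,3S)-7-(benzyloxy)-2-[4-(benzyloxy)-3-methoxyphenyl]-3-(hydroxymethyl)-2,3-dihydro-1-benzofuran-5-yl]-2,3-dihydro-4H-chromen-4-one | COc1cc([C@@H]2Oc3c(OCc4ccccc4)cc([C@H]4CC(=O)c5c(OCc6ccccc6)cc(OCc6ccccc6)cc5O4)cc3[C@H]2CO)ccc1OCc1ccccc1
F4 | step 11 | 4-{(2S)-2-[3-(benzyloxy)-5-bromo-2-hydroxyphenyl]-1-bromo-3-hydroxypropyl}-2-methoxyphenol | COc1cc(C(Br)[C@H](CO)c2cc(Br)cc(OCc3ccccc3)c2O)ccc1O
F5 | step 9 | (4R)-3-[(2R,3R)-2-[2-(allyloxy)-3-(benzyloxy)-5-bromophenyl]-3-[4-(allyloxy)-3-methoxyphenyl]-3-(triethylsilyloxy)propanoyl]-4-benzyl-1,3-oxazolidin-2-one | COc1cc([C@H](O[Si](CC)(CC)CC)[C@H](C(=O)N2C(=O)OC[C@H]2Cc2ccccc2)c2cc(Br)cc(OCc3ccccc3)c2OCC=C)ccc1OCC=C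
F6 | step 9 | (2S,3R)-2-[2-(allyloxy)-3-(benzyloxy)-5-bromophenyl]-3-[4-(allyloxy)-3-methoxyphenyl]-3-(triethylsilyloxy)propan-1-ol | COc1cc([C@H](O[Si](CC)(CC)CC)[C@H](CO)c2cc(Br)cc(OCc3ccccc3)c2OCC=C)ccc1OCC=C
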